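The readings were generated by integration for an exercise, noise included.

X came slowly in this flask, and I wanted to know how much of the slowing lay with the catalyst D.

- summer: Q 0.80 M; D 5 mol%; the very flask that is asked about, followed so far
- flask: Q 0.80 M; D 5 mol%

- summer (time / h: X / %, Q / %): 2.00: 2.6, 97.9; 6.00: 5.8, 94.3; 10.0: 9.0, 90.9; 15.0: 10.8, 88.3; 25.0: 14.4, 84.9; 30.0: 15.7, 83.5

(standard deviation of a reading: 0.5 percentage points)

- no earlier run changes the charge of D; that part of a forecast is a guess

- apparent order in D when 30% of the Q are converted (percent change of the rate of making X for one percent more D charged)

Q still stood at 83.5% of its charge after 30.0 h, so I froze it and counted X per D charged. The first reading, 2.6% of the charge as X after 2.00 h on a loading of 5 mol%, gave 0.260 h⁻¹ for the start turnover: the X made per D charged per hour with Q close to its charge (the usual term is turnover frequency).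

Between 15.0 h and 30.0 h the same count was 0.0653 h⁻¹, less than the start turnover. With Q at 84.9% of its charge, that left a working share of 29.6%, a rough reading given a scatter of 0.5 percentage points on so small a first value.

The run stopped at 15.7% X, short of the 30% conversion asked about. My own reckoning was this: the rate is the start turnover times D charged times Q times the working share. At a fixed conversion Q is the same, so if the working share there does not change with the charge, the rate follows D charged and the order is 1. That "if" was a guess.

The forecast gave 1.1, slightly above mine, with a range from 0.7 to 1.8, and said: “No run varied D, so this is a guess.”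

The flask gave 1.0, inside that range.

    Q + D → D + X (k = 0.00510 M⁻¹ min⁻¹)
    2 D → G (k = 0.0180 M⁻¹ min⁻¹)

At the charge, each D made X at 5.9 d⁻¹ (my start turnover, read from the run, was 6.24 d⁻¹) and went into G at 2.07 d⁻¹ per D, which is less, so each D lost went with about 2.85 X made. When 30% of the Q was converted in the flask, after 5.50 d, D was 8.06% of the catalyst and G was 91.9%.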